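**Numbering.** Carotenoid numbering is used: unprimed atoms belong to the open-chain half, primed atoms to the ring half.

## The problem

1. The target is a C50 carotenoid in which an all-E undecaene (C3=C4 through C7'=C8', five methyl branches) joins an open end (carbinol C1, stereocenter C2 bearing a prenyl group) to an ε-ring (C1'–C6') that carries an (E)-4-hydroxy-3-methylbut-2-enyl chain at C2'.
2. The chromophore does not survive acid, light or oxidants, so both end groups and all three stereocenters must be finished before the chain is assembled, and the chain must be joined under mild base at disubstituted double bonds.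
3. The ring is the hard part: C2' and C6' flank the quaternary C1' and are trans, C6' is doubly allylic (to C4'=C5' and to the chain), and the C4'=C5' bond tends to move into conjugation as C5'=C6'.
4. C2' can control C6' (1,3 across C1'), but a chair closure from an E-olefin puts both chains equatorial and gives the cis ring, so the trans ring needs a thermodynamic relay or an encoded olefin geometry.
5. C2 lies 23 bonds from the ring and cannot be controlled by it, yet C2 and C2' carry the same substituent set (a CMe2X carbon, a CH2–CH=C(CH3) arm, a two-carbon link to a methyl-bearing sp2 carbon) with the same sense of chirality.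
6. The feature that makes the key step possible is the C1'–C6' ring bond. It joins a gem-dimethyl carbon (a latent tertiary cation, present in the opened ring as an isopropenyl group on C2') to C6', the γ-carbon of a C5'(CH3)=C6'–C7'=C8'–C9'(=O) dienone.
7. Opened at that bond, atoms C1', C16', C17', C2', C3', C4', C5', C18' and the first two side-chain carbons are the ten carbons of ring-cleaved limonene, with C2' = C4 of limonene; the same mapping holds for C2 of the open end.
8. The groups that will not stand rough treatment are the primary allylic alcohol, the tertiary carbinol next to the allylic C2–H, and the doubly allylic C6'–H.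

## Retrosynthesis

**Polyene (36 ← 35 ← 32 + 28; 32 ← 12 + 29).** The allylic alcohol of 36 is taken back to the ethyl enoate 35, which keeps that alkene electron-poor through all acid and base steps. 35 is cut at C11=C12 and C11'=C12' into phosphonium salts 28 and 12 and the symmetrical C10 dialdehyde 29. These bonds are disubstituted and their Z isomers are strained and revert on heating; the neighbouring C9=C10 and C13=C14 bonds are trisubstituted and would form with poor geometric control. The precursors are two C20 salts of similar size. The forward reactions must give mono-olefination of 29 and must not touch the ester.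

**Ring salt (12 ← 11 ← 10).** C10' and C11' are removed as a vinyl nucleophile, leaving the α-ionone-type methyl ketone 10. The alternative of building C7'=C8' by olefination of a ring aldehyde would pass through an aldehyde that epimerizes and conjugates easily. The forward steps are 1,2-addition and ionization with allylic transposition.

**Ring (10 ← 9 ← 8, key).** The C1'–C6' bond is cut. Cutting C5'–C6' (aldol) or C4'=C5' (metathesis) would leave the quaternary carbon and both ring stereocenters to be made in an open chain. Cutting C1'–C6' removes the ring, the quaternary centre, the ring double bond and C6' together and leaves the open-chain trienoate 8 with one stereocenter. The forward reaction must protonate only the isopropenyl group, lose the proton from C4', and allow C6' to be equilibrated to trans (9 → 10).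

**Dienone (8 ← 5 ← 4 ← 3).** The C6'–C10' carbons are removed from 8 as an acetylide and an acetone enol ether (propargyl Claisen logic), leaving methyl ketone 4. The enoate of 4 comes from the aldehyde of keto aldehyde 3 by olefination. A direct olefination of the ketone with a four-carbon reagent has no good precedent; the geometry at C5'=C6' is irrelevant because the bond is consumed in the ring closure.

**Chiral source (3 ← 1).** 3 is (S)-limonene 1 with its ring double bond cleaved. All ten carbons and the stereocenter are used, and no stereocenter has to be made.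

**Open-end salt (28 ← 26 ← 23 + 25; 25 ← 24).** The salt comes from tetraenol 26, cut at the C6–C7 sp2–sp2 bond into dienyl iodide 23 and dienylstannane 25 (from enynol 24). This cut is chosen over olefination at C5=C6 because the trisubstituted C5=C6 bond can then be made stereospecifically from an alkyne.

**Open-end chiral piece (23 ← 21 ← 19 ← 18 ← 17 ← 15 ← 14 ← 1).** Iodide 23 comes from enyne 21 by methyl-metalation, 21 from enone 19, 19 from ketone 18 by dehydrogenation, and 18 from the silyl-protected keto aldehyde 17 by olefination. 17 is ring-cleaved α-terpineol silyl ether 15, and α-terpineol 14 is hydrated 1. The same enantiomer of 1 therefore supplies C2 and C2', and only C6' has to be relayed.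

## Roads not taken

**Alternative 1:** The most obvious plan keeps the C20 + C10 + C20 Wittig assembly but makes each end with its own stereocontrol. The open end would be set by oxazolidinone-auxiliary prenylation to give A1. The ring would come from a preformed cyclohexene ester A2, with C6' set by kinetic deconjugative protonation of its dienolate. This needs two unrelated stereo-setting exercises plus auxiliary attachment and removal, and a silyl group on the allylic alcohol throughout the enolate chemistry. The proton should enter A2 anti to the axial C1' methyl group, which gives the 2',6'-cis ring, the opposite of what is wanted. The chosen plan buys one stereocenter for both ends and makes the ring with all its carbons in one step.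

**Alternative 2:** The ring could be built by catalytic desymmetrization of 4,4-dimethylcyclohexa-2,5-dienone. A copper-catalysed enantioselective conjugate addition would give A3; a second, trans-selective conjugate addition with enolate methylation would follow, and the C4' oxygen would be removed through an enol triflate. This is a strong route to the trans ring by substrate control. It costs extra redox steps to erase the carbonyl, needs the side chain to be elaborated from an allyl group, and gives no help with C2, which would need a second asymmetric reaction. The limonene plan needs no asymmetric reaction.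

**Alternative 3:** A late biomimetic closure would assemble the open-chain C50 polyene A4 and close the ring last, with acid or with a carotenoid cyclase (terpene cyclase class). Acid cannot tell the isopropenyl group from eleven conjugated double bonds and destroys the chromophore. A cyclase would be expected to fold the chain through the all-equatorial chair and give the 2',6'-cis ring. Once the polyene is in place there is no carbonyl handle left for equilibrating C6'. The ring must therefore be closed before the chain is built, as in the chosen plan.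

Key step: step 5

**Assumptions.**
- Read from the SMILES, the open end is 2R, the ring is 2'S,6'R (the C2' and C6' chains trans), the side-chain double bond is E and the polyene is all-E.
- (S)-(−)-Limonene 1, (2E,4E,6E)-2,7-dimethylocta-2,4,6-trienedial 29 and (2E)-3-methylpent-2-en-4-yn-1-ol 24 are taken as commercial.

## Steps

Step 1
Reactants: 1 (S)-(−)-limonene
Product: 3 (3S)-6-oxo-3-(prop-1-en-2-yl)heptanal, via limonene ozonide 2 (not isolated)
Conditions: O3 (1.0 equiv, dye end point), CH2Cl2, −78 °C; then PPh3, −78 °C to rt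
Reagents that add atoms: ozone [O-][O+]=O
Why: Chemoselective ozonolysis: the trisubstituted ring alkene is more electron-rich than the 1,1-disubstituted isopropenyl group and takes the single equivalent of ozone; reductive cleavage of the ozonide leaves the limonene stereocenter untouched as the future C2'.

Step 2
Reactants: 3 (3S)-6-oxo-3-(prop-1-en-2-yl)heptanal
Product: 4 ethyl (2E,5S)-2-methyl-8-oxo-5-(prop-1-en-2-yl)non-2-enoate
Conditions: Ph3P=C(CH3)CO2Et (1.1 equiv), CH2Cl2, rt
Reagents that add atoms: ethyl 2-(triphenylphosphoranylidene)propanoate CCOC(=O)C(C)=P(c1ccccc1)(c1ccccc1)c1ccccc1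
Why: Wittig olefination with a stabilized ylide reacts only at the aldehyde and gives the E-trisubstituted enoate; the enoate carries the future allylic alcohol as an acid-proof, electron-poor alkene.

Step 3
Reactants: 4 ethyl (2E,5S)-2-methyl-8-oxo-5-(prop-1-en-2-yl)non-2-enoate
Product: 5 ethyl (2E,5S)-8-hydroxy-2,8-dimethyl-5-(prop-1-en-2-yl)dec-2-en-9-ynoate
Conditions: HC≡CMgBr (1.3 equiv), THF, −40 to 0 °C; aq. NH4Cl
Reagents that add atoms: ethynylmagnesium bromide C#C[Mg]Br
Why: Grignard 1,2-addition to the methyl ketone, which is far more electrophilic than the α-methyl enoate at low temperature; the new carbinol centre (both epimers) is destroyed in step 4.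

Step 4
Reactants: 5 ethyl (2E,5S)-8-hydroxy-2,8-dimethyl-5-(prop-1-en-2-yl)dec-2-en-9-ynoate
Product: 8 ethyl (2E,5S,10E)-2,8-dimethyl-12-oxo-5-(prop-1-en-2-yl)trideca-2,8,10-trienoate, via propargyl isopropenyl ether 6 (not isolated), via allenyl ketone 7 (not isolated)
Conditions: 2-methoxypropene (4 equiv), TsOH (0.5 mol%), toluene, 100 °C, sealed; then NaOEt (5 mol%), EtOH, 0 °C
Reagents that add atoms: 2-methoxypropene COC(C)=C
Why: Saucy–Marbet rearrangement: acetal exchange gives 6, the propargyl Claisen shift gives β-ketoallene 7, and catalytic base moves the allene into conjugation as the 10E dienone. The product should be an 8E/8Z mixture, which is used as such because that double bond is consumed in step 5.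

Step 5
Reactants: 8 ethyl (2E,5S,10E)-2,8-dimethyl-12-oxo-5-(prop-1-en-2-yl)trideca-2,8,10-trienoate
Product: 9 ethyl (2E)-2-methyl-4-[(1S,5RS)-4,6,6-trimethyl-5-[(1E)-3-oxobut-1-en-1-yl]cyclohex-3-en-1-yl]but-2-enoate
Conditions: 85% H3PO4 (3 equiv), toluene, 30 °C
Reagents that add atoms: none
Why: Only the isopropenyl group can be protonated on carbon, because both trisubstituted alkenes are conjugated to carbonyl groups and take protons on oxygen; the tertiary cation C1' therefore forms next to the limonene stereocenter and is captured by C6', the γ-carbon of the dienone, in a 6-endo-trig cation–olefin closure through a chair with the C2' chain equatorial. The closest known reactions are the phosphoric acid cyclization of pseudoionone to α-ionone and of its 2-methyl homolog to α-irone, from which this substrate differs only in how the same cation is generated. Loss of a proton from C4' of the resulting C5' cation gives the trisubstituted C4'=C5' bond, the kinetic outcome in this acid, and the C7'=C8' enone is E. The step thus creates the ring, the quaternary C1', the position of the ring double bond and the stereocenter C6' from an open chain with one stereocenter. The configuration at C6' follows the geometry of C5'=C6' in the chair (E gives the 2',6'-cis ring, Z the trans ring), so both C6' epimers are expected from the 8E/8Z mixture and the step is deliberately not asked to control C6'; that is left to the thermodynamic relay from C2' in step 6. The step does need chemoselective protonation, ring closure faster than hydride shift or proton loss toward C2' (helped by the 1,5-placement of cation and π-nucleophile), and regioselective proton loss (helped by the mild acid and short contact time).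

Step 6
Reactants: 9 ethyl (2E)-2-methyl-4-[(1S,5RS)-4,6,6-trimethyl-5-[(1E)-3-oxobut-1-en-1-yl]cyclohex-3-en-1-yl]but-2-enoate
Product: 10 ethyl (2E)-2-methyl-4-[(1S,5R)-4,6,6-trimethyl-5-[(1E)-3-oxobut-1-en-1-yl]cyclohex-3-en-1-yl]but-2-enoate
Conditions: NaOEt (0.2 equiv), EtOH, 20 °C, monitored to equilibrium; chromatography, residual cis epimer resubmitted
Reagents that add atoms: none
Why: Vinylogous epimerization: C6'–H is γ to the enone carbonyl and allylic, so catalytic ethoxide equilibrates C6' through the extended dienolate. The trans isomer (C2' chain equatorial, C6' chain pseudoaxial) avoids the A(1,2) strain against the C5' methyl and the double gauche contact with the C1' methyls that burden the cis isomer, as in the known cis-to-trans equilibration of α-irone. The fixed C2' centre thereby sets C6' as R.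

Step 7
Reactants: 10 ethyl (2E)-2-methyl-4-[(1S,5R)-4,6,6-trimethyl-5-[(1E)-3-oxobut-1-en-1-yl]cyclohex-3-en-1-yl]but-2-enoate
Product: 11 ethyl (2E)-4-[(1S,5R)-5-[(1E)-3-hydroxy-3-methylpenta-1,4-dien-1-yl]-4,6,6-trimethylcyclohex-3-en-1-yl]-2-methylbut-2-enoate
Conditions: CH2=CHMgBr (1.2 equiv), THF, −78 °C; aq. NH4Cl
Reagents that add atoms: vinylmagnesium bromide C=C[Mg]Br
Why: Chemoselective Grignard 1,2-addition to the enone carbonyl; the hindered α-methyl enoate is left alone at −78 °C, and the carbinol configuration does not matter because that carbon becomes sp2 in step 8.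

Step 8
Reactants: 11 ethyl (2E)-4-[(1S,5R)-5-[(1E)-3-hydroxy-3-methylpenta-1,4-dien-1-yl]-4,6,6-trimethylcyclohex-3-en-1-yl]-2-methylbut-2-enoate
Product: 12 [(2E,4E)-5-[(1R,5S)-5-[(2E)-4-ethoxy-3-methyl-4-oxobut-2-en-1-yl]-2,6,6-trimethylcyclohex-2-en-1-yl]-3-methylpenta-2,4-dien-1-yl]triphenylphosphonium bromide
Conditions: PPh3·HBr (1.05 equiv), MeOH, 0 °C to rt; crystallization
Reagents that add atoms: triphenylphosphine hydrobromide [PH+](c1ccccc1)(c1ccccc1)c1ccccc1.[Br-]
Why: Standard carotenoid phosphonium salt formation: the bis-allylic tertiary alcohol ionizes to a pentadienyl cation that PPh3 captures at the primary terminus (SN1 with allylic transposition), giving mainly the 2E,4E salt. C6' is untouched because the cation is trapped faster than it loses H-6'.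

Step 9
Reactants: 1 (S)-(−)-limonene
Product: 14 (S)-α-terpineol, via hydroxyalkylmercury acetate 13 (not isolated)
Conditions: Hg(OAc)2 (1.0 equiv), THF/H2O 1:1, rt; then 3 M NaOH, NaBH4, 0 °C
Reagents that add atoms: water O; mercury diacetate CC(=O)O[Hg]OC(C)=O (its atoms stay only in intermediate 13)
Why: Oxymercuration–demercuration: the 1,1-disubstituted alkene is mercurated much faster than the trisubstituted ring alkene, water adds at the tertiary carbon, and NaBH4 replaces mercury by hydrogen; the stereocenter is not involved.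

Step 10
Reactants: 14 (S)-α-terpineol
Product: 15 triethyl{[2-[(1S)-4-methylcyclohex-3-en-1-yl]propan-2-yl]oxy}silane
Conditions: Et3SiOTf (1.2 equiv), 2,6-lutidine, CH2Cl2, 0 °C
Reagents that add atoms: triethylsilyl trifluoromethanesulfonate CC[Si](CC)(CC)OS(=O)(=O)C(F)(F)F
Why: Silylation of the tertiary alcohol with a silyl triflate; the ether prevents lactol formation after ring cleavage and alkoxide-triggered fragmentation or dehydration in the carbonyl steps.

Step 11
Reactants: 15 triethyl{[2-[(1S)-4-methylcyclohex-3-en-1-yl]propan-2-yl]oxy}silane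
Product: 17 (3S)-6-oxo-3-[2-(triethylsilyloxy)propan-2-yl]heptanal, via ozonide 16 (not isolated)
Conditions: O3, CH2Cl2, −78 °C; then PPh3, −78 °C to rt
Reagents that add atoms: ozone [O-][O+]=O
Why: Ozonolysis of the only alkene with reductive work-up; the stereocenter is the future C2 with the same arm assignment as in 3.

Step 12
Reactants: 17 (3S)-6-oxo-3-[2-(triethylsilyloxy)propan-2-yl]heptanal
Product: 18 (5S)-8-methyl-5-[2-(triethylsilyloxy)propan-2-yl]non-7-en-2-one
Conditions: i-PrPPh3I (1.1 equiv), n-BuLi (1.05 equiv), THF, 0 °C; then 17, −78 °C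
Reagents that add atoms: isopropyltriphenylphosphonium iodide CC(C)[P+](c1ccccc1)(c1ccccc1)c1ccccc1.[I-]
Why: Wittig olefination with the non-stabilized isopropylidene ylide is selective for the aldehyde over the methyl ketone at −78 °C and installs the prenyl group.

Step 13
Reactants: 18 (5S)-8-methyl-5-[2-(triethylsilyloxy)propan-2-yl]non-7-en-2-one
Product: 19 (3E,5R)-8-methyl-5-[2-(triethylsilyloxy)propan-2-yl]nona-3,7-dien-2-one
Conditions: IBX (2 equiv), 4-methoxypyridine N-oxide (2 equiv), DMSO, rt
Reagents that add atoms: none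
Why: IBX dehydrogenation of the ketone through its enol; only the CH2–CH2 side can give an enone, and the E isomer forms. The descriptor changes from S to R only because the ranking of the substituents changes.

Step 14
Reactants: 19 (3E,5R)-8-methyl-5-[2-(triethylsilyloxy)propan-2-yl]nona-3,7-dien-2-one
Product: 21 (3E,5R)-8-methyl-5-[2-(triethylsilyloxy)propan-2-yl]nona-3,7-dien-1-yne, via dienyl phosphate 20 (not isolated)
Conditions: LDA (1.1 equiv), THF, −78 °C; ClP(O)(OEt)2; then LDA (2.3 equiv), −78 to 0 °C; H2O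
Reagents that add atoms: diethyl chlorophosphate CCOP(Cl)(=O)OCC (its atoms stay only in intermediate 20)
Why: Ketone-to-alkyne conversion through an enol phosphate: kinetic deprotonation at the methyl group and O-phosphorylation give 20, which eliminates with more amide base to the terminal alkyne. The γ-hydrogen at the stereocenter is kinetically much less acidic than the methyl hydrogens.

Step 15
Reactants: 21 (3E,5R)-8-methyl-5-[2-(triethylsilyloxy)propan-2-yl]nona-3,7-dien-1-yne
Product: 23 (1E,3E,5R)-1-iodo-2,8-dimethyl-5-[2-(triethylsilyloxy)propan-2-yl]nona-1,3,7-triene, via alkenylalane 22 (not isolated)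
Conditions: Me3Al (2 equiv), Cp2ZrCl2 (0.2 equiv), CH2Cl2, 0 °C to rt; then I2, THF, −30 °C
Reagents that add atoms: trimethylaluminium C[Al](C)C; iodine II
Why: Zirconium-catalysed carboalumination (Negishi) adds methyl and aluminium syn across the terminal alkyne with methyl on the internal carbon; iodinolysis of 22 with retention gives the E-trisubstituted iodide and so fixes the C5=C6 geometry of the target.

Step 16
Reactants: 24 (2E)-3-methylpent-2-en-4-yn-1-ol
Product: 25 (2E,4E)-3-methyl-5-(tributylstannyl)penta-2,4-dien-1-ol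
Conditions: Bu3SnH (1.1 equiv), PdCl2(PPh3)2 (2 mol%), THF, 0 °C
Reagents that add atoms: tributyltin hydride CCCC[SnH](CCCC)CCCC
Why: Palladium-catalysed syn hydrostannation of the terminal alkyne places tin on the terminal carbon and gives the E,E-dienylstannane.

Step 17
Reactants: 23 (1E,3E,5R)-1-iodo-2,8-dimethyl-5-[2-(triethylsilyloxy)propan-2-yl]nona-1,3,7-triene; 25 (2E,4E)-3-methyl-5-(tributylstannyl)penta-2,4-dien-1-ol
Product: 26 (2E,4E,6E,8E,10R)-3,7,13-trimethyl-10-[2-(triethylsilyloxy)propan-2-yl]tetradeca-2,4,6,8,12-pentaen-1-ol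
Conditions: PdCl2(MeCN)2 (5 mol%), DMF, rt, dark
Reagents that add atoms: none
Why: Stille coupling of the alkenyl iodide with the alkenylstannane forms the C6–C7 bond with retention of geometry at both sp2 carbons; the free hydroxyl is tolerated.

Step 18
Reactants: 26 (2E,4E,6E,8E,10R)-3,7,13-trimethyl-10-[2-(triethylsilyloxy)propan-2-yl]tetradeca-2,4,6,8,12-pentaen-1-ol
Product: 28 [(2E,4E,6E,8E,10R)-10-(2-hydroxypropan-2-yl)-3,7,13-trimethyltetradeca-2,4,6,8,12-pentaen-1-yl]triphenylphosphonium bromide, via silyl-protected phosphonium bromide 27 (not isolated)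
Conditions: PPh3·HBr (1.2 equiv), MeOH, 0 °C to rt
Reagents that add atoms: triphenylphosphine hydrobromide [PH+](c1ccccc1)(c1ccccc1)c1ccccc1.[Br-]
Why: Ionization of the polyenylic primary alcohol and capture of the cation by PPh3 at the primary terminus, as in retinyl phosphonium salt formation; the slight excess of the acidic salt in methanol then removes the tertiary triethylsilyl ether of 27 by methanolysis.

Step 19
Reactants: 12 [(2E,4E)-5-[(1R,5S)-5-[(2E)-4-ethoxy-3-methyl-4-oxobut-2-en-1-yl]-2,6,6-trimethylcyclohex-2-en-1-yl]-3-methylpenta-2,4-dien-1-yl]triphenylphosphonium bromide; 29 (2E,4E,6E)-2,7-dimethylocta-2,4,6-trienedial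
Product: 32 ethyl (2E)-4-[(1S,5R)-5-[(1E,3E,5E,7E,9E,11E)-3,7,12-trimethyl-13-oxotrideca-1,3,5,7,9,11-hexaen-1-yl]-4,6,6-trimethylcyclohex-3-en-1-yl]-2-methylbut-2-enoate, via ylide 30 (not isolated), via 11'Z aldehyde 31 (not isolated)
Conditions: 29 (3 equiv), NaOEt (1.1 equiv), EtOH/CH2Cl2, 0 °C to rt; AcOH; then EtOH, 78 °C, dark
Reagents that add atoms: none
Why: Wittig reaction of the semi-stabilized ylide 30 with one formyl group of the dialdehyde used in excess; the 11'Z isomer 31 formed alongside is strained (H-10' against the C13' methyl) and isomerizes thermally to the all-E aldehyde. Ethoxide matches the ethyl ester.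

Step 20
Reactants: 32 ethyl (2E)-4-[(1S,5R)-5-[(1E,3E,5E,7E,9E,11E)-3,7,12-trimethyl-13-oxotrideca-1,3,5,7,9,11-hexaen-1-yl]-4,6,6-trimethylcyclohex-3-en-1-yl]-2-methylbut-2-enoate; 28 [(2E,4E,6E,8E,10R)-10-(2-hydroxypropan-2-yl)-3,7,13-trimethyltetradeca-2,4,6,8,12-pentaen-1-yl]triphenylphosphonium bromide
Product: 35 ethyl (2E)-4-[(1S,5R)-5-[(1E,3E,5E,7E,9E,11E,13E,15E,17E,19E,21E,23R)-23-(2-hydroxypropan-2-yl)-3,7,12,16,20,26-hexamethylheptacosa-1,3,5,7,9,11,13,15,17,19,21,25-dodecaen-1-yl]-4,6,6-trimethylcyclohex-3-en-1-yl]-2-methylbut-2-enoate, via ylide 33 (not isolated), via 11Z ester 34 (not isolated)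
Conditions: NaOEt (1.2 equiv), EtOH/CH2Cl2, 0 °C to rt; AcOH; then EtOH/heptane, 80 °C, dark, N2
Reagents that add atoms: none
Why: Second Wittig reaction forms C11=C12 and completes the C50 skeleton; the strained 11Z isomer 34 reverts thermally to the all-E polyene. No stereocenter is touched, since C2–H and C6'–H are not acidic toward ethoxide.

Step 21
Reactants: 35 ethyl (2E)-4-[(1S,5R)-5-[(1E,3E,5E,7E,9E,11E,13E,15E,17E,19E,21E,23R)-23-(2-hydroxypropan-2-yl)-3,7,12,16,20,26-hexamethylheptacosa-1,3,5,7,9,11,13,15,17,19,21,25-dodecaen-1-yl]-4,6,6-trimethylcyclohex-3-en-1-yl]-2-methylbut-2-enoate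
Product: 36 target CNP0409952.2
Conditions: i-Bu2AlH (3.5 equiv), CH2Cl2, −78 °C; aq. potassium sodium tartrate
Reagents that add atoms: none
Why: 1,2-Reduction of the conjugated ester by the aluminium hydride gives the E-allylic alcohol without touching the polyene; the tertiary hydroxyl only consumes one equivalent of hydride.

## Compound list

1 | (S)-(−)-limonene, (4S)-1-methyl-4-(prop-1-en-2-yl)cyclohex-1-ene | CC1=CC[C@H](CC1)C(C)=C | starting material
2 | limonene ozonide, (4S)-1-methyl-4-(prop-1-en-2-yl)-7,8,9-trioxabicyclo[4.2.1]nonane (mixture at the two ozonide carbons) | CC12CC[C@H](C(C)=C)CC(OO1)O2 | intermediate (not isolated)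
3 | (3S)-6-oxo-3-(prop-1-en-2-yl)heptanal | O=CC[C@H](CCC(C)=O)C(C)=C | intermediate
4 | ethyl (2E,5S)-2-methyl-8-oxo-5-(prop-1-en-2-yl)non-2-enoate | CCOC(=O)/C(C)=C/C[C@H](CCC(C)=O)C(C)=C | intermediate
5 | ethyl (2E,5S)-8-hydroxy-2,8-dimethyl-5-(prop-1-en-2-yl)dec-2-en-9-ynoate (both C8 epimers) | CCOC(=O)/C(C)=C/C[C@H](CCC(C)(O)C#C)C(C)=C | intermediate
6 | ethyl (2E,5S)-2,8-dimethyl-5-(prop-1-en-2-yl)-8-(prop-1-en-2-yloxy)dec-2-en-9-ynoate | CCOC(=O)/C(C)=C/C[C@H](CCC(C)(OC(C)=C)C#C)C(C)=C | intermediate (not isolated)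
7 | ethyl (2E,5S)-2,8-dimethyl-12-oxo-5-(prop-1-en-2-yl)trideca-2,8,9-trienoate (allenyl ketone) | CCOC(=O)/C(C)=C/C[C@H](CCC(C)=C=CCC(C)=O)C(C)=C | intermediate (not isolated)
8 | ethyl (2E,5S,10E)-2,8-dimethyl-12-oxo-5-(prop-1-en-2-yl)trideca-2,8,10-trienoate (8E/8Z mixture) | CCOC(=O)/C(C)=C/C[C@H](CCC(C)=C/C=C/C(C)=O)C(C)=C | intermediate
9 | ethyl (2E)-2-methyl-4-[(1S,5RS)-4,6,6-trimethyl-5-[(1E)-3-oxobut-1-en-1-yl]cyclohex-3-en-1-yl]but-2-enoate (both C6' epimers) | CCOC(=O)/C(C)=C/C[C@@H]1CC=C(C)C(/C=C/C(C)=O)C1(C)C | intermediate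
10 | ethyl (2E)-2-methyl-4-[(1S,5R)-4,6,6-trimethyl-5-[(1E)-3-oxobut-1-en-1-yl]cyclohex-3-en-1-yl]but-2-enoate (2',6'-trans) | CCOC(=O)/C(C)=C/C[C@@H]1CC=C(C)[C@@H](/C=C/C(C)=O)C1(C)C | intermediate
11 | ethyl (2E)-4-[(1S,5R)-5-[(1E)-3-hydroxy-3-methylpenta-1,4-dien-1-yl]-4,6,6-trimethylcyclohex-3-en-1-yl]-2-methylbut-2-enoate (both carbinol epimers) | CCOC(=O)/C(C)=C/C[C@@H]1CC=C(C)[C@@H](/C=C/C(C)(O)C=C)C1(C)C | intermediate
12 | [(2E,4E)-5-[(1R,5S)-5-[(2E)-4-ethoxy-3-methyl-4-oxobut-2-en-1-yl]-2,6,6-trimethylcyclohex-2-en-1-yl]-3-methylpenta-2,4-dien-1-yl]triphenylphosphonium bromide | CCOC(=O)/C(C)=C/C[C@@H]1CC=C(C)[C@@H](/C=C/C(C)=C/C[P+](c2ccccc2)(c2ccccc2)c2ccccc2)C1(C)C.[Br-] | intermediate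
13 | acetoxy{2-hydroxy-2-[(1S)-4-methylcyclohex-3-en-1-yl]propyl}mercury (both carbinol epimers) | CC1=CC[C@H](CC1)C(C)(O)C[Hg]OC(C)=O | intermediate (not isolated)
14 | (S)-α-terpineol, 2-[(1S)-4-methylcyclohex-3-en-1-yl]propan-2-ol | CC1=CC[C@H](CC1)C(C)(C)O | intermediate
15 | triethyl{[2-[(1S)-4-methylcyclohex-3-en-1-yl]propan-2-yl]oxy}silane | CC1=CC[C@H](CC1)C(C)(C)O[Si](CC)(CC)CC | intermediate
16 | ozonide of 15, triethyl{[2-[(4S)-1-methyl-7,8,9-trioxabicyclo[4.2.1]nonan-4-yl]propan-2-yl]oxy}silane | CC12CC[C@H](C(C)(C)O[Si](CC)(CC)CC)CC(OO1)O2 | intermediate (not isolated)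
17 | (3S)-6-oxo-3-[2-(triethylsilyloxy)propan-2-yl]heptanal | O=CC[C@H](CCC(C)=O)C(C)(C)O[Si](CC)(CC)CC | intermediate
18 | (5S)-8-methyl-5-[2-(triethylsilyloxy)propan-2-yl]non-7-en-2-one | CC(C)=CC[C@H](CCC(C)=O)C(C)(C)O[Si](CC)(CC)CC | intermediate
19 | (3E,5R)-8-methyl-5-[2-(triethylsilyloxy)propan-2-yl]nona-3,7-dien-2-one | CC(C)=CC[C@H](/C=C/C(C)=O)C(C)(C)O[Si](CC)(CC)CC | intermediate
20 | diethyl (3E,5R)-8-methyl-5-[2-(triethylsilyloxy)propan-2-yl]nona-1,3,7-trien-2-yl phosphate | CC(C)=CC[C@H](/C=C/C(=C)OP(=O)(OCC)OCC)C(C)(C)O[Si](CC)(CC)CC | intermediate (not isolated)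
21 | (3E,5R)-8-methyl-5-[2-(triethylsilyloxy)propan-2-yl]nona-3,7-dien-1-yne | CC(C)=CC[C@H](/C=C/C#C)C(C)(C)O[Si](CC)(CC)CC | intermediate
22 | dimethyl{(1E,3E,5R)-2,8-dimethyl-5-[2-(triethylsilyloxy)propan-2-yl]nona-1,3,7-trien-1-yl}alumane | CC(C)=CC[C@H](/C=C/C(C)=C/[Al](C)C)C(C)(C)O[Si](CC)(CC)CC | intermediate (not isolated)
23 | (1E,3E,5R)-1-iodo-2,8-dimethyl-5-[2-(triethylsilyloxy)propan-2-yl]nona-1,3,7-triene | CC(C)=CC[C@H](/C=C/C(C)=C/I)C(C)(C)O[Si](CC)(CC)CC | intermediate
24 | (2E)-3-methylpent-2-en-4-yn-1-ol | C#C/C(C)=C/CO | starting material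
25 | (2E,4E)-3-methyl-5-(tributylstannyl)penta-2,4-dien-1-ol | CCCC[Sn](CCCC)(CCCC)/C=C/C(C)=C/CO | intermediate
26 | (2E,4E,6E,8E,10R)-3,7,13-trimethyl-10-[2-(triethylsilyloxy)propan-2-yl]tetradeca-2,4,6,8,12-pentaen-1-ol | CC(C)=CC[C@H](/C=C/C(C)=C/C=C/C(C)=C/CO)C(C)(C)O[Si](CC)(CC)CC | intermediate
27 | [(2E,4E,6E,8E,10R)-3,7,13-trimethyl-10-[2-(triethylsilyloxy)propan-2-yl]tetradeca-2,4,6,8,12-pentaen-1-yl]triphenylphosphonium bromide | CC(C)=CC[C@H](/C=C/C(C)=C/C=C/C(C)=C/C[P+](c1ccccc1)(c1ccccc1)c1ccccc1)C(C)(C)O[Si](CC)(CC)CC.[Br-] | intermediate (not isolated)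
28 | [(2E,4E,6E,8E,10R)-10-(2-hydroxypropan-2-yl)-3,7,13-trimethyltetradeca-2,4,6,8,12-pentaen-1-yl]triphenylphosphonium bromide | CC(C)=CC[C@H](/C=C/C(C)=C/C=C/C(C)=C/C[P+](c1ccccc1)(c1ccccc1)c1ccccc1)C(C)(C)O.[Br-] | intermediate
29 | (2E,4E,6E)-2,7-dimethylocta-2,4,6-trienedial | O=C/C(C)=C/C=C/C=C(C)/C=O | starting material
30 | ylide of 12, ethyl (2E)-2-methyl-4-[(1S,5R)-4,6,6-trimethyl-5-[(1E,3E)-3-methyl-5-(triphenyl-λ5-phosphanylidene)penta-1,3-dien-1-yl]cyclohex-3-en-1-yl]but-2-enoate | CCOC(=O)/C(C)=C/C[C@@H]1CC=C(C)[C@@H](/C=C/C(C)=C/C=P(c2ccccc2)(c2ccccc2)c2ccccc2)C1(C)C | intermediate (not isolated)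
31 | 11'Z isomer of 32 (5Z in the trideca-hexaenyl chain) | CCOC(=O)/C(C)=C/C[C@@H]1CC=C(C)[C@@H](/C=C/C(C)=C/C=C\C(C)=C\C=C\C=C(C)\C=O)C1(C)C | intermediate (not isolated)
32 | ethyl (2E)-4-[(1S,5R)-5-[(1E,3E,5E,7E,9E,11E)-3,7,12-trimethyl-13-oxotrideca-1,3,5,7,9,11-hexaen-1-yl]-4,6,6-trimethylcyclohex-3-en-1-yl]-2-methylbut-2-enoate | CCOC(=O)/C(C)=C/C[C@@H]1CC=C(C)[C@@H](/C=C/C(C)=C/C=C/C(C)=C/C=C/C=C(C)/C=O)C1(C)C | intermediate
33 | ylide of 28, (3R,4E,6E,8E,10E)-2,6,10-trimethyl-3-(3-methylbut-2-en-1-yl)-12-(triphenyl-λ5-phosphanylidene)dodeca-4,6,8,10-tetraen-2-ol | CC(C)=CC[C@H](/C=C/C(C)=C/C=C/C(C)=C/C=P(c1ccccc1)(c1ccccc1)c1ccccc1)C(C)(C)O | intermediate (not isolated)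
34 | 11Z isomer of 35 | CC(C)=CC[C@H](/C=C/C(C)=C/C=C/C(C)=C/C=C\C(C)=C\C=C\C=C(C)\C=C\C=C(C)\C=C\[C@@H]1C(C)=CC[C@@H](C/C=C(\C)C(=O)OCC)C1(C)C)C(C)(C)O | intermediate (not isolated)
35 | ethyl (2E)-4-[(1S,5R)-5-[(1E,3E,5E,7E,9E,11E,13E,15E,17E,19E,21E,23R)-23-(2-hydroxypropan-2-yl)-3,7,12,16,20,26-hexamethylheptacosa-1,3,5,7,9,11,13,15,17,19,21,25-dodecaen-1-yl]-4,6,6-trimethylcyclohex-3-en-1-yl]-2-methylbut-2-enoate | CC(C)=CC[C@H](/C=C/C(C)=C/C=C/C(C)=C/C=C/C(C)=C/C=C/C=C(C)/C=C/C=C(C)/C=C/[C@@H]1C(C)=CC[C@@H](C/C=C(\C)C(=O)OCC)C1(C)C)C(C)(C)O | intermediate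
36 | target CNP0409952.2, (2E)-4-[(1S,5R)-5-[(1E,3E,5E,7E,9E,11E,13E,15E,17E,19E,21E,23R)-23-(2-hydroxypropan-2-yl)-3,7,12,16,20,26-hexamethylheptacosa-1,3,5,7,9,11,13,15,17,19,21,25-dodecaen-1-yl]-4,6,6-trimethylcyclohex-3-en-1-yl]-2-methylbut-2-en-1-ol | CC(C)=CC[C@H](/C=C/C(C)=C/C=C/C(C)=C/C=C/C(C)=C/C=C/C=C(C)/C=C/C=C(C)/C=C/[C@@H]1C(C)=CC[C@@H](C/C=C(\C)CO)C1(C)C)C(C)(C)O | target

## Count and risks

Total steps: 21. Longest linear sequence: 11 (steps 1–8, 19, 20, 21; the open-end line 9–15, 17, 18, 20, 21 is equally long).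

**Step 5 (key step).** The most likely failures are erosion of C2' by a 1,2-hydride shift or proton loss from the C1' cation before the deactivated dienone captures it, and drift of the ring double bond into conjugation by reprotonation.
Fallback: close the ring at the aldehyde level and attach the three-carbon ketone unit afterwards. Setting out from 5, a vanadate-catalysed Meyer–Schuster rearrangement gives the enal ethyl (2E,5S)-2,8-dimethyl-10-oxo-5-(prop-1-en-2-yl)deca-2,8-dienoate F1. Condensation with aniline gives its N-phenyl imine F2, which is cyclized in cold concentrated H2SO4 (the classical citral-anil closure) and hydrolysed to the ring aldehyde ethyl (2E)-4-[(1S,5RS)-5-formyl-4,6,6-trimethylcyclohex-3-en-1-yl]-2-methylbut-2-enoate F3. Aldol condensation of F3 with acetone (NaOEt) returns to the route at 9.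

**Step 6.** The ring double bond may migrate into conjugation with the enone faster than C6' epimerizes, or the equilibrium may leave too much cis epimer.
Fallback: encode the trans ring in the olefin geometry and close under kinetic control. Setting out from 8, the 8Z isomer ethyl (2E,5S,8Z,10E)-2,8-dimethyl-12-oxo-5-(prop-1-en-2-yl)trideca-2,8,10-trienoate F4 is separated by chromatography, and the 8E isomer is re-equilibrated with iodine and light. F4 is cyclized with ClSO3H in 2-nitropropane at −78 °C, where the chair places C7' axial and the geometry should be retained. This returns to the route directly at 10.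

**Step 13.** Over-oxidation through the γ-position would erase the stereocenter, and the silyl ether may be lost oxidatively.
Fallback: a two-stage Saegusa–Ito dehydrogenation. Setting out from 18, Me3SiI and (Me3Si)2NH give the thermodynamic trimethylsilyl enol ether F5 (C3=C4 enol ether, stereocenter as in 18), and Pd(OAc)2 in MeCN converts F5 to the enone, returning at 19.

**Step 14.** Deprotonation at the γ-stereocenter would racemize it, and amide may add to the dienyl phosphate during the double elimination.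
Fallback: build C5=C6 and C9=C10 by olefination instead of through the alkyne. Setting out from 19, Horner–Wadsworth–Emmons reaction with triethyl phosphonoacetate gives ethyl (2E,4E,6R)-3,9-dimethyl-6-[2-(triethylsilyloxy)propan-2-yl]deca-2,4,8-trienoate F6 (2Z isomer removed by chromatography). i-Bu2AlH reduction gives the dienol F7 and MnO2 the dienal F8. A second Horner–Wadsworth–Emmons reaction with triethyl 3-methyl-4-phosphonocrotonate gives ethyl (2E,4E,6E,8E,10R)-3,7,13-trimethyl-10-[2-(triethylsilyloxy)propan-2-yl]tetradeca-2,4,6,8,12-pentaenoate F9, and i-Bu2AlH reduction returns to the route at 26.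

**Step 18.** The polyenyl cation may lose the C2 proton (retro-type rearrangement), HBr may add to the prenyl group, or desilylation may be incomplete.
Fallback: reverse the polarity of the last Wittig reaction so that the open end never meets acid. Setting out from 26, MnO2 gives the aldehyde (2E,4E,6E,8E,10R)-3,7,13-trimethyl-10-[2-(triethylsilyloxy)propan-2-yl]tetradeca-2,4,6,8,12-pentaenal F10. Separately, 32 is reduced with NaBH4 to the allylic alcohol F11 and converted with PPh3·HBr into the C30 phosphonium bromide F12. Wittig reaction of F12 with F10 (NaOEt, then thermal isomerization) gives the triethylsilyl ether F13 of the C50 ester, and Bu4NF removes the silyl group, returning to the route at 35.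

## Further compounds

F1 | step 5 | ethyl (2E,5S)-2,8-dimethyl-10-oxo-5-(prop-1-en-2-yl)deca-2,8-dienoate (8E/8Z) | CCOC(=O)/C(C)=C/C[C@H](CCC(C)=CC=O)C(C)=C
F2 | step 5 | ethyl (2E,5S)-2,8-dimethyl-10-(phenylimino)-5-(prop-1-en-2-yl)deca-2,8-dienoate | CCOC(=O)/C(C)=C/C[C@H](CCC(C)=CC=Nc1ccccc1)C(C)=C
F3 | step 5 | ethyl (2E)-4-[(1S,5RS)-5-formyl-4,6,6-trimethylcyclohex-3-en-1-yl]-2-methylbut-2-enoate | CCOC(=O)/C(C)=C/C[C@@H]1CC=C(C)C(C=O)C1(C)C
F4 | step 6 | ethyl (2E,5S,8Z,10E)-2,8-dimethyl-12-oxo-5-(prop-1-en-2-yl)trideca-2,8,10-trienoate | CCOC(=O)/C(C)=C/C[C@H](CC/C(C)=C\C=C\C(C)=O)C(C)=C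
F5 | step 13 | thermodynamic trimethylsilyl enol ether of 18, triethyl{[2-methyl-3-(3-methylbut-2-en-1-yl)-6-(trimethylsilyloxy)hept-5-en-2-yl]oxy}silane (stereocenter as in 18) | CC(C)=CC[C@H](CC=C(C)O[Si](C)(C)C)C(C)(C)O[Si](CC)(CC)CC
F6 | step 14 | ethyl (2E,4E,6R)-3,9-dimethyl-6-[2-(triethylsilyloxy)propan-2-yl]deca-2,4,8-trienoate | CCOC(=O)/C=C(C)/C=C/[C@@H](CC=C(C)C)C(C)(C)O[Si](CC)(CC)CC
F7 | step 14 | (2E,4E,6R)-3,9-dimethyl-6-[2-(triethylsilyloxy)propan-2-yl]deca-2,4,8-trien-1-ol | OC/C=C(C)/C=C/[C@@H](CC=C(C)C)C(C)(C)O[Si](CC)(CC)CC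
F8 | step 14 | (2E,4E,6R)-3,9-dimethyl-6-[2-(triethylsilyloxy)propan-2-yl]deca-2,4,8-trienal | O=C/C=C(C)/C=C/[C@@H](CC=C(C)C)C(C)(C)O[Si](CC)(CC)CC
F9 | step 14 | ethyl (2E,4E,6E,8E,10R)-3,7,13-trimethyl-10-[2-(triethylsilyloxy)propan-2-yl]tetradeca-2,4,6,8,12-pentaenoate | CCOC(=O)/C=C(C)/C=C/C=C(C)/C=C/[C@@H](CC=C(C)C)C(C)(C)O[Si](CC)(CC)CC
F10 | step 18 | (2E,4E,6E,8E,10R)-3,7,13-trimethyl-10-[2-(triethylsilyloxy)propan-2-yl]tetradeca-2,4,6,8,12-pentaenal | CC(C)=CC[C@H](/C=C/C(C)=C/C=C/C(C)=C/C=O)C(C)(C)O[Si](CC)(CC)CC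
F11 | step 18 | ethyl (2E)-4-[(1S,5R)-5-[(1E,3E,5E,7E,9E,11E)-13-hydroxy-3,7,12-trimethyltrideca-1,3,5,7,9,11-hexaen-1-yl]-4,6,6-trimethylcyclohex-3-en-1-yl]-2-methylbut-2-enoate | CCOC(=O)/C(C)=C/C[C@@H]1CC=C(C)[C@@H](/C=C/C(C)=C/C=C/C(C)=C/C=C/C=C(C)/CO)C1(C)C
F12 | step 18 | [(2E,4E,6E,8E,10E,12E)-13-[(1R,5S)-5-[(2E)-4-ethoxy-3-methyl-4-oxobut-2-en-1-yl]-2,6,6-trimethylcyclohex-2-en-1-yl]-2,7,11-trimethyltrideca-2,4,6,8,10,12-hexaen-1-yl]triphenylphosphonium bromide | CCOC(=O)/C(C)=C/C[C@@H]1CC=C(C)[C@@H](/C=C/C(C)=C/C=C/C(C)=C/C=C/C=C(C)/C[P+](c2ccccc2)(c2ccccc2)c2ccccc2)C1(C)C.[Br-]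
F13 | step 18 | triethylsilyl ether of 35 at the tertiary hydroxyl | CC(C)=CC[C@H](/C=C/C(C)=C/C=C/C(C)=C/C=C/C(C)=C/C=C/C=C(C)/C=C/C=C(C)/C=C/[C@@H]1C(C)=CC[C@@H](C/C=C(\C)C(=O)OCC)C1(C)C)C(C)(C)O[Si](CC)(CC)CC
A1 | alternative 1 | (4R)-4-benzyl-3-[(2R)-2-ethenyl-5-methylhex-4-enoyl]-1,3-oxazolidin-2-one | CC(C)=CC[C@H](C=C)C(=O)N1[C@H](Cc2ccccc2)COC1=O
A2 | alternative 1 | methyl (5S)-5-[(2E)-4-{[tert-butyl(dimethyl)silyl]oxy}-3-methylbut-2-en-1-yl]-2,6,6-trimethylcyclohex-1-ene-1-carboxylate | COC(=O)C1=C(C)CC[C@@H](C/C=C(\C)CO[Si](C)(C)C(C)(C)C)C1(C)C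
A3 | alternative 2 | (5R)-4,4-dimethyl-5-(prop-2-en-1-yl)cyclohex-2-en-1-one | C=CC[C@@H]1CC(=O)C=CC1(C)C
A4 | alternative 3 | open-chain C50 seco-precursor with an isopropenyl group on C2' in place of the ring | C=C(C)[C@H](C/C=C(\C)CO)CC/C(C)=C/C=C/C(C)=C/C=C/C(C)=C/C=C/C=C(C)/C=C/C=C(C)/C=C/C=C(C)/C=C/[C@@H](CC=C(C)C)C(C)(C)O
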